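The flask holds 2.50 equivalents of L to X, and X is the limiting reagent, since two L for each X need less than the L charged.

| setting | north-east | south | north-west | flask |
|---|---|---|---|---|
| X | 20 mM | 20 mM | 10 mM | 20 mM |
| L | 34 mM | 75 mM | 50 mM | 50.0 mM |
| remark | run made earlier | run made earlier | run made earlier |  |
| time |  |  |  | 3.0 min |

- north-east (time / s: D / %): 10.0: 14.9; 15.0: 18.6; 30.0: 25.4; 60.0: 25.4; 120: 17.7
- south (time / s: D / %): 10.0: 28.2; 15.0: 32.6; 30.0: 36.7; 60.0: 26.1; 120: 11.5
- north-west (time / s: D / %): 10.0: 21.0; 15.0: 26.3; 30.0: 32.7; 60.0: 27.9; 120: 14.2

(standard deviation of a reading: 0.5 percentage points)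

- on the list of suspects stand: X + L -> J; D <-> Q; X + L -> D; L + D -> G; L + J -> G

- time up to 3.0 min at which D stands highest
- the amount of D, in percent of the X charged, at that time

Which runs can you read across? The north-west run has the flask's L but half its X, while the north-east and south runs have the flask's X, so I bracket the flask with those two.

How high, then? Their highest readings, both at 30.0 s, are 25.4% and 36.7%. These give 9.9 percentage points per doubling of L: that is the peak gain, the rise of the highest D reading for each doubling of the L charge with X held at 20 mM. The flask's L lies 0.556 doublings above the north-east run, so I expect 30.9%.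

When? The north-east run reads the same 25.4% at 30.0 s and 60.0 s, so I put its peak near 45.0 s. If that time shrinks in inverse proportion to L, I put the flask's peak near 0.510 min.

The forecast gives 31.3% at 0.58 min, for a flask that “lies midway between the north-east and south runs on a log L scale”. Its height stands 0.40 points above mine, and its time is 0.0700 min later than mine.

The flask gives 31.5% at 0.548 min.

    X + L → J (k = 0.0300 M⁻¹ s⁻¹)
    D ⇌ Q (K = 5.80, k = 0.0240 s⁻¹)
    X + L → D (k = 0.590 M⁻¹ s⁻¹)
    L + D → G (k = 0.200 M⁻¹ s⁻¹)
    L + J → G (k = 1.70 M⁻¹ s⁻¹)

Changing the L charge alone from the north-east run carries the best D, without the scatter, from 26.0% to 31.5%, and the peak gain over 0.556 doublings makes that step 5.5 points. For the neighbour with the same X and 85 mM of L, the peak gain gives 38.5%, and that flask reaches 38.4%.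

Readings and results come from a simulation with made-up constants, and the scatter is random.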